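**Plan**

1. Target numbering used below: ring C1 (C=O), C2=C3, C4 (OMe), C5 (CH2), C6 (quaternary); side chain C7 (CH–CH3), C8 (CH(OAc)Ar). Retrosynthetic cuts, in order: the acetate; the allyl group (its CH2–CH= and O8 are folded back into a δ-lactone); C4–OMe back to a C4 ketone; the ring bond C5–C6; the lactone C=C; the furyl–C6 bond; the C7–C8 aldol bond.
2. Enabling feature: C1 and C4 both carry oxygen (1,4), so C5 and C6 are both α-carbons of like (donor) polarity. C6 is made an acceptor as the β-carbon of an α,β-unsaturated δ-lactone built from the two inner allyl carbons and O8. C1–C4 with the cis C2=C3, and the methyl that becomes C5, are stored as a 5-methylfuran-2-yl ring (a masked (Z)-ene-1,4-dione).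
3. Forward order: anti-aldol, Weinreb amide, furyl ketone, unsaturated δ-lactone (first ring), furan oxidation with intramolecular Michael closure of the carbocycle (second ring, spiro), C4 reduction and O-methylation, lactone to lactol, Wittig opening to allyl plus C8–OH, acetylation.
4. Stereochemistry: C7 and C8 from the auxiliary-controlled anti-aldol; C6 in the key step, relayed from the C7 methyl through the lactone ring; C4 from catalyst-controlled asymmetric transfer hydrogenation.

Key step: step 5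

Remark: 1, 2 and 6 are taken as commercial, and DMDO as a freshly prepared acetone solution. Lactols 15 and 16 are carried as epimer mixtures because those centres are removed later. The descriptors of C7 (R in 3–5, 8, 9; S from 10 on) and of the quaternary carbon (S in 12–17; R in 18, 19) change only through CIP ranking, not through any change of geometry.

**Step 1**
Reactants: 1 3,4,5-trimethoxybenzaldehyde; 2 (4S)-4-benzyl-3-propanoyl-1,3-oxazolidin-2-one
Product: 4 (4S)-4-benzyl-3-[(2R,3S)-3-hydroxy-2-methyl-3-(3,4,5-trimethoxyphenyl)propanoyl]-1,3-oxazolidin-2-one, via O-trimethylsilyl aldol adduct 3 (not isolated)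
Conditions: MgCl2 (0.2 equiv), Et3N, Me3SiCl, EtOAc, rt; then CF3CO2H (cat.), MeOH
Reagents that add atoms: none
Why: Evans magnesium-halide-catalysed direct anti-aldol reaction, in which the chelated (Z)-magnesium enolate of the imide should be attacked by the non-enolisable aryl aldehyde on the face away from the benzyl group through a boat-like transition state, setting the methyl-bearing carbon (2R) and the carbinol carbon (3S) of the anti adduct, with in-flask silylation driving turnover and the silyl group leaving on acidic methanolysis.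

**Step 2**
Reactants: 4 (4S)-4-benzyl-3-[(2R,3S)-3-hydroxy-2-methyl-3-(3,4,5-trimethoxyphenyl)propanoyl]-1,3-oxazolidin-2-one
Product: 5 (2R,3S)-3-hydroxy-N-methoxy-N,2-dimethyl-3-(3,4,5-trimethoxyphenyl)propanamide
Conditions: MeNH(OMe)·HCl, AlMe3, CH2Cl2, −20 to 0 °C
Reagents that add atoms: N,O-dimethylhydroxylamine hydrochloride, CNOC.Cl
Why: Aluminium-amide transamidation of the imide (Weinreb amide formation), assisted by the free β-hydroxyl, should release the auxiliary without touching either stereocentre.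

**Step 3**
Reactants: 5 (2R,3S)-3-hydroxy-N-methoxy-N,2-dimethyl-3-(3,4,5-trimethoxyphenyl)propanamide; 6 2-methylfuran
Product: 8 (2R,3S)-3-hydroxy-2-methyl-1-(5-methylfuran-2-yl)-3-(3,4,5-trimethoxyphenyl)propan-1-one, via 5-methyl-2-furyllithium 7 (not isolated)
Conditions: 6 (3 equiv), n-BuLi (2.8 equiv), THF, 0 °C; then 5, −78 to 0 °C; aq NH4Cl
Reagents that add atoms: none
Why: Weinreb ketone synthesis, in which the furyllithium (one equivalent is spent on the hydroxyl) adds once to give a stable chelated tetrahedral intermediate, so the epimerisable α-methyl ketone should appear only on quench.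

**Step 4**
Reactants: 8 (2R,3S)-3-hydroxy-2-methyl-1-(5-methylfuran-2-yl)-3-(3,4,5-trimethoxyphenyl)propan-1-one
Product: 10 (5S,6S)-5-methyl-4-(5-methylfuran-2-yl)-6-(3,4,5-trimethoxyphenyl)-5,6-dihydro-2H-pyran-2-one, via ester ylide 9 (not isolated)
Conditions: Ph3P=C=C=O (1.3 equiv), toluene, 110 °C
Reagents that add atoms: (triphenylphosphoranylidene)ketene, O=C=C=P(c1ccccc1)(c1ccccc1)c1ccccc1
Why: The alcohol adds to the cumulated ylide and the resulting ester ylide should close the α,β-unsaturated δ-lactone by intramolecular Wittig reaction with the furyl ketone under neutral conditions, which makes the former ketone carbon the lactone β-carbon and creates no new stereocentre (5,6-trans retained).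

**Step 5**
Reactants: 10 (5S,6S)-5-methyl-4-(5-methylfuran-2-yl)-6-(3,4,5-trimethoxyphenyl)-5,6-dihydro-2H-pyran-2-one
Product: 12 (4S,5S,6S)-5-methyl-4-(3,4,5-trimethoxyphenyl)-3-oxaspiro[5.5]undec-8-ene-2,7,10-trione, via (Z)-enedione 11 (not isolated)
Conditions: DMDO (1.1 equiv, acetone), CH2Cl2, −40 to 0 °C; evaporate; then DBU (0.3 equiv), MeCN, −20 °C to rt
Reagents that add atoms: dimethyldioxirane, CC1(C)OO1
Why: DMDO transfers one oxygen to the 2,5-disubstituted furan, which opens to the (Z)-ene-1,4-dione 11 (furan to cis-enedione oxidation; the lactone-conjugated alkene is too electron-poor to be epoxidised), and DBU then enolises the methyl ketone, whose enolate adds to the β-carbon of the unsaturated δ-lactone, an intramolecular Michael addition of a ketone enolate to a β,β-disubstituted enoate that forms an all-carbon quaternary centre. The carbocycle closes in the 6-(enolendo)-exo-trig mode, attack at the lactone β-carbon (ring of 6) being preferred over attack at the α-carbon (ring of 7). The one new stereocentre is the spiro carbon, controlled by the neighbouring methyl-bearing carbon: A(1,2) strain with the acyl group holds that methyl pseudoaxial on the half-chair lactone, and the tethered enolate, which approaches from the exocyclic side, should bond on the opposite face (trans to CH3). The step needs C–C Michael closure to win over 5-exo aldol addition of the same enolate to the ring-side ketone; the aldol is reversible while the Michael closure is strongly exergonic and ends in the stabilised enolate of 12, so a catalytic equilibrating base should funnel material to 12. The Z geometry needed for closure is delivered by the furan ring itself, and the only other acidic site, the lactone γ-CH, is less readily enolised than the methyl ketone.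

**Step 6**
Reactants: 12 (4S,5S,6S)-5-methyl-4-(3,4,5-trimethoxyphenyl)-3-oxaspiro[5.5]undec-8-ene-2,7,10-trione
Product: 13 (4S,5S,6S,10R)-10-hydroxy-5-methyl-4-(3,4,5-trimethoxyphenyl)-3-oxaspiro[5.5]undec-8-ene-2,7-dione
Conditions: RuCl(p-cymene)[(R,R)-TsDPEN] (2 mol %), KOtBu (2 mol %), iPrOH, rt
Reagents that add atoms: none
Why: Noyori asymmetric transfer hydrogenation should reduce only the less hindered enone carbonyl (C10, flanked by CH=CH and CH2; C7 is shielded by the spiro carbon and the lactone is inert), the alkenyl group taking the role of the aryl group in the CH/π-organised transition state so that the (R,R) catalyst gives the (10R)-alcohol under reagent control, as in C4-selective reductions of 6,6-disubstituted cyclohex-2-ene-1,4-diones.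

**Step 7**
Reactants: 13 (4S,5S,6S,10R)-10-hydroxy-5-methyl-4-(3,4,5-trimethoxyphenyl)-3-oxaspiro[5.5]undec-8-ene-2,7-dione
Product: 14 (4S,5S,6S,10R)-10-methoxy-5-methyl-4-(3,4,5-trimethoxyphenyl)-3-oxaspiro[5.5]undec-8-ene-2,7-dione
Conditions: MeI, Ag2O, 4 Å MS, CH2Cl2, rt, dark
Reagents that add atoms: iodomethane, CI
Why: Silver-oxide-mediated Williamson etherification under non-basic conditions should methylate the allylic alcohol with retention at C10 and without enolising the γ-hydroxy enone.

**Step 8**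
Reactants: 14 (4S,5S,6S,10R)-10-methoxy-5-methyl-4-(3,4,5-trimethoxyphenyl)-3-oxaspiro[5.5]undec-8-ene-2,7-dione
Product: 15 (4S,5S,6S,10R)-10-methoxy-5-methyl-4-(3,4,5-trimethoxyphenyl)-3-oxaspiro[5.5]undec-8-ene-2,7-diol (C-2/C-7 epimer mixture)
Conditions: i-Bu2AlH (3 equiv), CH2Cl2, −78 °C; aq KNaC4H4O6
Reagents that add atoms: none
Why: Low-temperature i-Bu2AlH reduction should stop the lactone at the lactol (stable tetrahedral aluminate) while also reducing the enone carbonyl 1,2 to the allylic alcohol, and both new centres are transient so the mixture is carried on.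

**Step 9**
Reactants: 15 (4S,5S,6S,10R)-10-methoxy-5-methyl-4-(3,4,5-trimethoxyphenyl)-3-oxaspiro[5.5]undec-8-ene-2,7-diol (C-2/C-7 epimer mixture)
Product: 16 (4S,5S,6S,10R)-2-hydroxy-10-methoxy-5-methyl-4-(3,4,5-trimethoxyphenyl)-3-oxaspiro[5.5]undec-8-en-7-one (C-2 anomer mixture)
Conditions: MnO2 (excess), CH2Cl2, rt
Reagents that add atoms: none
Why: Activated MnO2 oxidises allylic alcohols selectively, so the ring carbinol should return to the enone while the saturated lactol, which still masks the benzylic C8 oxygen, is left.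

**Step 10**
Reactants: 16 (4S,5S,6S,10R)-2-hydroxy-10-methoxy-5-methyl-4-(3,4,5-trimethoxyphenyl)-3-oxaspiro[5.5]undec-8-en-7-one (C-2 anomer mixture)
Product: 18 megaphone (4R,6R)-6-[(1S,2S)-1-hydroxy-1-(3,4,5-trimethoxyphenyl)propan-2-yl]-4-methoxy-6-(prop-2-en-1-yl)cyclohex-2-en-1-one, via hydroxy aldehyde 17 (not isolated)
Conditions: Ph3PCH3Br (4 equiv), KOtBu (3.8 equiv), THF, 0 °C; then 16, 0 °C to rt
Reagents that add atoms: methyltriphenylphosphonium bromide, C[P+](c1ccccc1)(c1ccccc1)c1ccccc1.[Br-]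
Why: Wittig methylenation of the ring-opened hydroxy aldehyde tautomer of the lactol should turn the two former lactone carbons into the allyl group and free the C8 hydroxyl, the aldehyde reacting well before the neopentyl-type enone carbonyl next to the quaternary carbon.

**Step 11**
Reactants: 18 megaphone (4R,6R)-6-[(1S,2S)-1-hydroxy-1-(3,4,5-trimethoxyphenyl)propan-2-yl]-4-methoxy-6-(prop-2-en-1-yl)cyclohex-2-en-1-one
Product: 19 (1S,2S)-2-[(1R,5R)-5-methoxy-2-oxo-1-(prop-2-en-1-yl)cyclohex-3-en-1-yl]-1-(3,4,5-trimethoxyphenyl)propyl acetate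
Conditions: Ac2O, pyridine, DMAP (cat.), CH2Cl2, rt
Reagents that add atoms: acetic anhydride, CC(=O)OC(C)=O
Why: DMAP-catalysed acylation of the secondary benzylic alcohol should give the acetate with retention at C8.

**Compound list**

1 | 3,4,5-trimethoxybenzaldehyde | COc1cc(C=O)cc(OC)c1OC | starting material
2 | (4S)-4-benzyl-3-propanoyl-1,3-oxazolidin-2-one | CCC(=O)N1[C@@H](Cc2ccccc2)COC1=O | starting material
3 | (4S)-4-benzyl-3-[(2R,3S)-2-methyl-3-(3,4,5-trimethoxyphenyl)-3-(trimethylsilyloxy)propanoyl]-1,3-oxazolidin-2-one | O=C([C@H](C)[C@H](O[Si](C)(C)C)c1cc(OC)c(OC)c(OC)c1)N1[C@@H](Cc2ccccc2)COC1=O | intermediate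
4 | (4S)-4-benzyl-3-[(2R,3S)-3-hydroxy-2-methyl-3-(3,4,5-trimethoxyphenyl)propanoyl]-1,3-oxazolidin-2-one | O=C([C@H](C)[C@H](O)c1cc(OC)c(OC)c(OC)c1)N1[C@@H](Cc2ccccc2)COC1=O | intermediate
5 | (2R,3S)-3-hydroxy-N-methoxy-N,2-dimethyl-3-(3,4,5-trimethoxyphenyl)propanamide | CON(C)C(=O)[C@H](C)[C@H](O)c1cc(OC)c(OC)c(OC)c1 | intermediate
6 | 2-methylfuran | Cc1ccco1 | starting material
7 | 5-methyl-2-furyllithium | [Li]c1ccc(C)o1 | intermediate
8 | (2R,3S)-3-hydroxy-2-methyl-1-(5-methylfuran-2-yl)-3-(3,4,5-trimethoxyphenyl)propan-1-one | Cc1ccc(o1)C(=O)[C@H](C)[C@H](O)c2cc(OC)c(OC)c(OC)c2 | intermediate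
9 | (1S,2R)-2-methyl-3-(5-methylfuran-2-yl)-3-oxo-1-(3,4,5-trimethoxyphenyl)propyl (triphenylphosphoranylidene)acetate | Cc1ccc(o1)C(=O)[C@H](C)[C@H](OC(=O)C=P(c2ccccc2)(c3ccccc3)c4ccccc4)c5cc(OC)c(OC)c(OC)c5 | intermediate
10 | (5S,6S)-5-methyl-4-(5-methylfuran-2-yl)-6-(3,4,5-trimethoxyphenyl)-5,6-dihydro-2H-pyran-2-one (5,6-trans) | O=C1C=C(c2ccc(C)o2)[C@H](C)[C@H](O1)c3cc(OC)c(OC)c(OC)c3 | intermediate
11 | (5S,6S)-5-methyl-4-[(2Z)-4-oxopent-2-enoyl]-6-(3,4,5-trimethoxyphenyl)-5,6-dihydro-2H-pyran-2-one | O=C1C=C(C(=O)/C=C\C(C)=O)[C@H](C)[C@H](O1)c2cc(OC)c(OC)c(OC)c2 | intermediate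
12 | (4S,5S,6S)-5-methyl-4-(3,4,5-trimethoxyphenyl)-3-oxaspiro[5.5]undec-8-ene-2,7,10-trione | O=C2C[C@]1([C@H](C)[C@H](O2)c3cc(OC)c(OC)c(OC)c3)CC(=O)C=CC1=O | intermediate
13 | (4S,5S,6S,10R)-10-hydroxy-5-methyl-4-(3,4,5-trimethoxyphenyl)-3-oxaspiro[5.5]undec-8-ene-2,7-dione | O=C2C[C@]1([C@H](C)[C@H](O2)c3cc(OC)c(OC)c(OC)c3)C[C@@H](O)C=CC1=O | intermediate
14 | (4S,5S,6S,10R)-10-methoxy-5-methyl-4-(3,4,5-trimethoxyphenyl)-3-oxaspiro[5.5]undec-8-ene-2,7-dione | O=C2C[C@]1([C@H](C)[C@H](O2)c3cc(OC)c(OC)c(OC)c3)C[C@@H](OC)C=CC1=O | intermediate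
15 | (4S,5S,6S,10R)-10-methoxy-5-methyl-4-(3,4,5-trimethoxyphenyl)-3-oxaspiro[5.5]undec-8-ene-2,7-diol (C-2/C-7 epimer mixture) | OC2C[C@]1([C@H](C)[C@H](O2)c3cc(OC)c(OC)c(OC)c3)C[C@@H](OC)C=CC1O | intermediate
16 | (4S,5S,6S,10R)-2-hydroxy-10-methoxy-5-methyl-4-(3,4,5-trimethoxyphenyl)-3-oxaspiro[5.5]undec-8-en-7-one (C-2 anomer mixture) | OC2C[C@]1([C@H](C)[C@H](O2)c3cc(OC)c(OC)c(OC)c3)C[C@@H](OC)C=CC1=O | intermediate
17 | 2-{(1S,5R)-1-[(1S,2S)-1-hydroxy-1-(3,4,5-trimethoxyphenyl)propan-2-yl]-5-methoxy-2-oxocyclohex-3-en-1-yl}acetaldehyde | O=CC[C@]1([C@H](C)[C@H](O)c2cc(OC)c(OC)c(OC)c2)C[C@@H](OC)C=CC1=O | intermediate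
18 | megaphone, (4R,6R)-6-[(1S,2S)-1-hydroxy-1-(3,4,5-trimethoxyphenyl)propan-2-yl]-4-methoxy-6-(prop-2-en-1-yl)cyclohex-2-en-1-one | C=CC[C@]1([C@H](C)[C@H](O)c2cc(OC)c(OC)c(OC)c2)C[C@@H](OC)C=CC1=O | intermediate
19 | (1S,2S)-2-[(1R,5R)-5-methoxy-2-oxo-1-(prop-2-en-1-yl)cyclohex-3-en-1-yl]-1-(3,4,5-trimethoxyphenyl)propyl acetate | C=CC[C@]1([C@H](C)[C@H](OC(C)=O)c2cc(OC)c(OC)c(OC)c2)C[C@@H](OC)C=CC1=O | target

**Step count and risks**

Total step count: 11. Longest linear sequence: 11 steps (1 to 19).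

Steps most likely to fail:

Step 5. The facial control of the Michael closure may be lost: the aryl group, trans to the methyl group, is pseudoaxial with it and then lies 1,3 to the attacked carbon on the face the enolate must use. Other failure processes are epimerisation of the lactone γ-carbon by vinylogous enolisation, drift into the reversible 5-exo aldol manifold, and Z-to-E isomerisation of the enedione. The fallback sets out from 10 and replaces cyclic by acyclic stereocontrol. i-Bu2AlH (CH2Cl2, −78 °C) should reduce the lactone to the lactol (5S,6S)-5-methyl-4-(5-methylfuran-2-yl)-6-(3,4,5-trimethoxyphenyl)-5,6-dihydro-2H-pyran-2-ol F1, the ring-chain tautomer of a (Z)-hydroxy enal. DMDO and then DBU, as in step 5, would close the carbocycle through the open-chain (Z)-enal, where allylic 1,3-strain holds the C7–H in the alkene plane and the enolate adds anti to the CH(OH)Ar group. The new aldehyde re-closes to the lactol (4S,5S,6R)-2-hydroxy-5-methyl-4-(3,4,5-trimethoxyphenyl)-3-oxaspiro[5.5]undec-8-ene-7,10-dione F2 (same spiro geometry as 12). Fétizon oxidation of the lactol (Ag2CO3 on Celite, toluene, reflux) comes back to the route at 12.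

Step 6. The catalyst may not distinguish the two flanks of the C10 carbonyl well enough (low or reversed facial selectivity), the electron-poor alkene may suffer conjugate reduction, or the ruthenium hydride may isomerise the allylic alcohol to the saturated 1,4-diketone. The fallback sets out from 12 and uses substrate control followed by inversion. Luche reduction (NaBH4, CeCl3·7H2O, MeOH, −78 °C) gives the C10 alcohols; any (10R)-alcohol is 13 itself. The epimer (4S,5S,6S,10S)-10-hydroxy-5-methyl-4-(3,4,5-trimethoxyphenyl)-3-oxaspiro[5.5]undec-8-ene-2,7-dione F3 would be inverted by Mitsunobu reaction (4-nitrobenzoic acid, PPh3, DIAD, THF) to (4S,5S,6S,10R)-5-methyl-2,7-dioxo-4-(3,4,5-trimethoxyphenyl)-3-oxaspiro[5.5]undec-8-en-10-yl 4-nitrobenzoate F4. Methanolysis (K2CO3, MeOH, 0 °C) comes back to the route at 13.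

Step 9 (with step 8). MnO2 may over-oxidise the lactol to the lactone, or oxidise the neopentyl-type allylic alcohol only sluggishly. The fallback sets out from 14 and avoids the reduction–reoxidation detour by masking the enone in the flask. PPh3 and Me3SiOTf (CH2Cl2, −78 °C) should add 1,4 to the enone to give the β-phosphonio silyl dienol ether [(4S,5S,6S,10R)-10-methoxy-5-methyl-2-oxo-4-(3,4,5-trimethoxyphenyl)-7-(trimethylsilyloxy)-3-oxaspiro[5.5]undec-7-en-9-yl]triphenylphosphonium triflate F5. i-Bu2AlH then reduces only the lactone, giving the lactol [(4S,5S,6S,10R)-2-hydroxy-10-methoxy-5-methyl-4-(3,4,5-trimethoxyphenyl)-7-(trimethylsilyloxy)-3-oxaspiro[5.5]undec-7-en-9-yl]triphenylphosphonium triflate F6. Bu4NF on work-up expels PPh3 and restores the enone, coming back to the route at 16 (15 is bypassed).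

**Further compounds**

F1 | step 5 | (5S,6S)-5-methyl-4-(5-methylfuran-2-yl)-6-(3,4,5-trimethoxyphenyl)-5,6-dihydro-2H-pyran-2-ol (anomer mixture) | OC1C=C(c2ccc(C)o2)[C@H](C)[C@H](O1)c3cc(OC)c(OC)c(OC)c3
F2 | step 5 | (4S,5S,6R)-2-hydroxy-5-methyl-4-(3,4,5-trimethoxyphenyl)-3-oxaspiro[5.5]undec-8-ene-7,10-dione (anomer mixture) | OC2C[C@]1([C@H](C)[C@H](O2)c3cc(OC)c(OC)c(OC)c3)CC(=O)C=CC1=O
F3 | step 6 | (4S,5S,6S,10S)-10-hydroxy-5-methyl-4-(3,4,5-trimethoxyphenyl)-3-oxaspiro[5.5]undec-8-ene-2,7-dione | O=C2C[C@]1([C@H](C)[C@H](O2)c3cc(OC)c(OC)c(OC)c3)C[C@H](O)C=CC1=O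
F4 | step 6 | (4S,5S,6S,10R)-5-methyl-2,7-dioxo-4-(3,4,5-trimethoxyphenyl)-3-oxaspiro[5.5]undec-8-en-10-yl 4-nitrobenzoate | O=C2C[C@]1([C@H](C)[C@H](O2)c3cc(OC)c(OC)c(OC)c3)C[C@@H](OC(=O)c4ccc(cc4)[N+](=O)[O-])C=CC1=O
F5 | step 9 | [(4S,5S,6S,10R)-10-methoxy-5-methyl-2-oxo-4-(3,4,5-trimethoxyphenyl)-7-(trimethylsilyloxy)-3-oxaspiro[5.5]undec-7-en-9-yl]triphenylphosphonium trifluoromethanesulfonate (C-9 epimers) | O=C2C[C@]1([C@H](C)[C@H](O2)c3cc(OC)c(OC)c(OC)c3)C[C@@H](OC)C([P+](c4ccccc4)(c5ccccc5)c6ccccc6)C=C1O[Si](C)(C)C.[O-]S(=O)(=O)C(F)(F)F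
F6 | step 9 | [(4S,5S,6S,10R)-2-hydroxy-10-methoxy-5-methyl-4-(3,4,5-trimethoxyphenyl)-7-(trimethylsilyloxy)-3-oxaspiro[5.5]undec-7-en-9-yl]triphenylphosphonium trifluoromethanesulfonate (C-2/C-9 epimers) | OC2C[C@]1([C@H](C)[C@H](O2)c3cc(OC)c(OC)c(OC)c3)C[C@@H](OC)C([P+](c4ccccc4)(c5ccccc5)c6ccccc6)C=C1O[Si](C)(C)C.[O-]S(=O)(=O)C(F)(F)F
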